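The target's eleven-membered ring is numbered C1 (exocyclic CH2), C2=C3, C4 (CMe2), C5 (ester), C8(Me)=C9. C2 and C5 are the ring-fusion atoms shared by the cyclobutane and the nine-membered ring of the caryophyllane skeleton, and the route rests on cutting that one C2–C5 bond. In a single operation a phenylthiyl radical adds to the exocyclic CH2, the cyclobutane opens to the eleven-membered ring with C1=C2, and O2 places oxygen on C5. The precursor is commercial (−)-caryophyllene oxide: its epoxide masks the strained E C8=C9 alkene, which thiyl radicals would isomerise, and is removed stereospecifically two steps later. The sulfide left at C1 later returns the exocyclic methylene and C2=C3.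

Key step: step 1

Remark: the ring numbering above is used for every intermediate. No stereocentre of the starting terpene survives beyond step 3, so the single stereocentre of the target comes from step 4. Where C5 or C2 is formed as both epimers the SMILES leaves it unmarked. The C1=C2 geometry of the allyl sulfides is not controlled and is drawn as the isomer with C3 and C11 trans; both isomers converge in step 7.

Step 1
Reactants: 1 (−)-caryophyllene oxide; 2 thiophenol
Product: 4 (8R,9R)-8,9-epoxy-4,4,8-trimethyl-1-(phenylthiomethyl)cycloundec-1-en-5-ol (both C5 epimers), via C5 hydroperoxide 3 (not isolated)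
Conditions: PhSH (1.3 equiv, syringe pump, 12 h), 2% O2 in N2 (slow stream), 1,1'-azobis(cyclohexanecarbonitrile) (0.2 equiv), PhCl (0.01 M), 90 °C; then PPh3 (1.5 equiv), rt
Reagents that add atoms: dioxygen, O=O
Why: Proposed new method: PhS• adds reversibly to the exocyclic CH2 of 1 to give the tertiary cyclobutylcarbinyl radical at C1, β-scission of the C2–C5 ring-fusion bond then forms the C1=C2 alkene and a secondary C5 radical (the alternative C2–C3 cleavage would give a primary radical and keep the nine-membered ring strained), O2 captures C5, and the peroxyl radical takes hydrogen from PhSH to carry the chain before PPh3 reduces hydroperoxide 3. The closest known reaction types are the thiyl-radical opening of the vinylcyclobutane unit of β-pinene, thiol–olefin co-oxygenation with ring opening of vinylcyclopropanes, and radical retro-cycloisomerisation of terpene vinylcyclobutanes started by hydrogen-atom transfer. No ring is closed by bond formation: the eleven-membered ring appears because the bond common to the four- and nine-membered rings is cut. C5 is the only new stereocentre and is left uncontrolled (it is erased in step 2 and reset in step 4), and the C1=C2 geometry does not matter because step 7 moves that double bond. The selectivity needed is thiyl attack at the exocyclic alkene alone, secured in the substrate by the epoxide that replaces the strained E C8=C9 alkene (which thiyl radicals would add to and isomerise), and ring opening ahead of capture of the C1 radical, for which the thiol is fed slowly, oxygen is kept lean and the solution is dilute and hot. The thiol feed must still be fast enough to reduce the C5 peroxyl radical before it adds across the ring to C2.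

Step 2
Reactants: 4 epoxy hydroxy sulfide
Product: 5 (8R,9R)-8,9-epoxy-4,4,8-trimethyl-1-(phenylthiomethyl)cycloundec-1-en-5-one
Conditions: (COCl)2, DMSO, CH2Cl2, −78 °C; Et3N, −78 to 0 °C
Reagents that add atoms: none
Why: Swern oxidation converts the hindered secondary alcohol under basic conditions that spare the sulfide and the epoxide, merges both C5 epimers into one ketone and removes the hydroxyl group that could open the epoxide across the ring.

Step 3
Reactants: 5 epoxy keto sulfide
Product: 6 (8E)-4,4,8-trimethyl-1-(phenylthiomethyl)cycloundeca-1,8-dien-5-one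
Conditions: Re2O7 (5 mol%), P(OPh)3 (1.5 equiv), toluene, 100 °C
Reagents that add atoms: none
Why: Rhenium-catalysed oxygen-atom transfer from an epoxide to a phosphite runs through a rhenium diolate and concerted alkene extrusion with retention, so the trans-epoxide should return the E C8=C9 alkene now that the radical step is past.

Step 4
Reactants: 6 achiral keto sulfide
Product: 7 (5R,8E)-4,4,8-trimethyl-1-(phenylthiomethyl)cycloundeca-1,8-dien-5-ol
Conditions: (S)-2-butyl-CBS-oxazaborolidine (0.2 equiv), catecholborane (1.5 equiv), toluene, −78 to −30 °C; MeOH, then aq. NaOH wash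
Reagents that add atoms: none
Why: Corey–Bakshi–Shibata reduction: the ketone binds the catalyst boron anti to its larger flank (quaternary C4, which behaves like the tert-alkyl or trichloromethyl group of the standard substrates) and hydride goes to the face that gives the (5R)-alcohol, while catecholborane at low temperature should not hydroborate the two trisubstituted alkenes.

Step 5
Reactants: 8 vanillic acid
Product: 10 3-methoxy-4-(triisopropylsilyloxy)benzoic acid, via bis-TIPS derivative 9 (not isolated)
Conditions: TIPSCl (2.3 equiv), imidazole (5 equiv), DMF, rt; then K2CO3, THF/MeOH/H2O, rt; 1 M HCl to pH 3, 0 °C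
Reagents that add atoms: chlorotriisopropylsilane, CC(C)[Si](Cl)(C(C)C)C(C)C
Why: Silylation of both acidic sites followed by selective hydrolysis of the labile silyl ester leaves the aryl TIPS ether, which blocks the phenol against self-acylation in step 6 and resists the basic species of steps 8 and 9.

Step 6
Reactants: 7 (5R)-alcohol; 10 protected vanillic acid
Product: 12 (5R,8E)-4,4,8-trimethyl-1-(phenylthiomethyl)cycloundeca-1,8-dien-5-yl 3-methoxy-4-(triisopropylsilyloxy)benzoate, via acid chloride 11 (not isolated)
Conditions: 10, (COCl)2, DMF (cat.), CH2Cl2, 0 °C to rt, evaporation; then 7, Et3N, DMAP (0.3 equiv), CH2Cl2, rt to 40 °C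
Reagents that add atoms: none
Why: Acid chloride formation and DMAP-catalysed acylation (nucleophilic catalysis) is the standard way to aroylate a hindered neopentyl-type secondary alcohol, and the C5 configuration is kept because the C5–O bond is not broken.

Step 7
Reactants: 12 ester sulfide
Product: 14 (5R,8E)-2-hydroxy-4,4,8-trimethyl-1-methylidenecycloundec-8-en-5-yl 3-methoxy-4-(triisopropylsilyloxy)benzoate (both C2 epimers), via allyl sulfoxide 13 (not isolated)
Conditions: mCPBA (1.05 equiv), CH2Cl2, −78 °C; aq. NaHCO3 wash; then P(OMe)3 (4 equiv), MeOH, 40 °C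
Reagents that add atoms: 3-chloroperoxybenzoic acid, O=C(OO)c1cccc(Cl)c1
Why: Oxidation at sulfur is far faster at −78 °C than epoxidation of the trisubstituted alkenes, and the allyl sulfoxide undergoes the Mislow–Evans [2,3]-sigmatropic shift to a sulfenate that the phosphite cleaves, giving the C2 alcohol and the exocyclic methylene at C1; C2 forms as both epimers, which is harmless because it becomes sp2 in step 9.

Step 8
Reactants: 14 allylic alcohol
Product: 15 (5R,8E)-2-(methoxycarbonyloxy)-4,4,8-trimethyl-1-methylidenecycloundec-8-en-5-yl 3-methoxy-4-(triisopropylsilyloxy)benzoate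
Conditions: ClCO2Me (3 equiv), pyridine, DMAP (cat.), CH2Cl2, 0 °C to rt
Reagents that add atoms: methyl chloroformate, COC(=O)Cl
Why: Acylation of the secondary allylic alcohol with a chloroformate installs the carbonate leaving group for ionisation by palladium.

Step 9
Reactants: 15 allylic carbonate
Product: 16 (5R,2E,8E)-4,4,8-trimethyl-1-methylidenecycloundeca-2,8-dien-5-yl 3-methoxy-4-(triisopropylsilyloxy)benzoate
Conditions: Pd(PPh3)4 (5 mol%), 1,4-dioxane (degassed), 90 °C
Reagents that add atoms: none
Why: Tsuji-type palladium-catalysed elimination: zerovalent palladium ionises the carbonate to a π-allyl complex over the exocyclic CH2, C1 and C2 with loss of CO2, and since the only β-hydrogens sit on C3 the elimination can give only the CH2=C1–C2=C3 diene, with E geometry at C2=C3 favoured because it keeps C1 away from the C4 gem-dimethyl group.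

Step 10
Reactants: 16 silyl-protected ester
Product: 17 target, (5R,2E,8E)-4,4,8-trimethyl-1-methylidenecycloundeca-2,8-dien-5-yl 4-hydroxy-3-methoxybenzoate
Conditions: Bu4NF (1.1 equiv), AcOH (1.2 equiv), THF, 0 °C
Reagents that add atoms: none
Why: Fluoride-mediated desilylation of the aryl silyl ether, buffered with acetic acid, frees the phenol without touching the hindered ester, the diene or the C5 stereocentre.

Compound list
1 | (−)-caryophyllene oxide, (1R,4R,5R,9S)-4,5-epoxycaryophyll-8(13)-ene | C[C@@]12CC[C@@H]3[C@H](CC3(C)C)C(=C)CC[C@H]1O2 | starting material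
2 | thiophenol | Sc1ccccc1 | starting material
3 | (8R,9R)-8,9-epoxy-5-hydroperoxy-4,4,8-trimethyl-1-(phenylthiomethyl)cycloundec-1-ene, C5 epimers | C[C@@]12CCC(OO)C(C)(C)C/C=C(\CSc3ccccc3)CC[C@H]1O2 | intermediate (not isolated)
4 | (8R,9R)-8,9-epoxy-4,4,8-trimethyl-1-(phenylthiomethyl)cycloundec-1-en-5-ol, C5 epimers | C[C@@]12CCC(O)C(C)(C)C/C=C(\CSc3ccccc3)CC[C@H]1O2 | intermediate
5 | (8R,9R)-8,9-epoxy-4,4,8-trimethyl-1-(phenylthiomethyl)cycloundec-1-en-5-one | C[C@@]12CCC(=O)C(C)(C)C/C=C(\CSc3ccccc3)CC[C@H]1O2 | intermediate
6 | (8E)-4,4,8-trimethyl-1-(phenylthiomethyl)cycloundeca-1,8-dien-5-one | O=C1CC/C(C)=C/CC/C(CSc2ccccc2)=C/CC1(C)C | intermediate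
7 | (5R,8E)-4,4,8-trimethyl-1-(phenylthiomethyl)cycloundeca-1,8-dien-5-ol | O[C@@H]1CC/C(C)=C/CC/C(CSc2ccccc2)=C/CC1(C)C | intermediate
8 | vanillic acid, 4-hydroxy-3-methoxybenzoic acid | COc1cc(C(=O)O)ccc1O | starting material
9 | triisopropylsilyl 3-methoxy-4-(triisopropylsilyloxy)benzoate | COc1cc(C(=O)O[Si](C(C)C)(C(C)C)C(C)C)ccc1O[Si](C(C)C)(C(C)C)C(C)C | intermediate (not isolated)
10 | 3-methoxy-4-(triisopropylsilyloxy)benzoic acid | COc1cc(C(=O)O)ccc1O[Si](C(C)C)(C(C)C)C(C)C | intermediate
11 | 3-methoxy-4-(triisopropylsilyloxy)benzoyl chloride | COc1cc(C(=O)Cl)ccc1O[Si](C(C)C)(C(C)C)C(C)C | intermediate (not isolated)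
12 | (5R,8E)-4,4,8-trimethyl-1-(phenylthiomethyl)cycloundeca-1,8-dien-5-yl 3-methoxy-4-(triisopropylsilyloxy)benzoate | COc1cc(C(=O)O[C@@H]2CC/C(C)=C/CC/C(CSc3ccccc3)=C/CC2(C)C)ccc1O[Si](C(C)C)(C(C)C)C(C)C | intermediate
13 | S-oxide of 12 (allyl phenyl sulfoxide, both sulfur epimers) | COc1cc(C(=O)O[C@@H]2CC/C(C)=C/CC/C(CS(=O)c3ccccc3)=C/CC2(C)C)ccc1O[Si](C(C)C)(C(C)C)C(C)C | intermediate (not isolated)
14 | (5R,8E)-2-hydroxy-4,4,8-trimethyl-1-methylidenecycloundec-8-en-5-yl 3-methoxy-4-(triisopropylsilyloxy)benzoate, C2 epimers | COc1cc(C(=O)O[C@@H]2CC/C(C)=C/CCC(=C)C(O)CC2(C)C)ccc1O[Si](C(C)C)(C(C)C)C(C)C | intermediate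
15 | C2 methyl carbonate of 14 | COc1cc(C(=O)O[C@@H]2CC/C(C)=C/CCC(=C)C(OC(=O)OC)CC2(C)C)ccc1O[Si](C(C)C)(C(C)C)C(C)C | intermediate
16 | (5R,2E,8E)-4,4,8-trimethyl-1-methylidenecycloundeca-2,8-dien-5-yl 3-methoxy-4-(triisopropylsilyloxy)benzoate | C=C1/C=C/C(C)(C)[C@H](OC(=O)c2ccc(O[Si](C(C)C)(C(C)C)C(C)C)c(OC)c2)CC/C(C)=C/CC1 | intermediate
17 | (5R,2E,8E)-4,4,8-trimethyl-1-methylidenecycloundeca-2,8-dien-5-yl 4-hydroxy-3-methoxybenzoate | C=C1/C=C/C(C)(C)[C@H](OC(=O)c2ccc(O)c(OC)c2)CC/C(C)=C/CC1 | target

Total steps: 10. Longest linear sequence: 9 (steps 1–4 and 6–10; step 5 is the side branch).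

Steps most likely to fail

Step 1. The tertiary C1 radical may be captured by O2 or by thiol before the four-membered ring opens. The C5 peroxyl radical may instead add across the ring to the new allyl sulfide alkene. Sulfur may also be oxidised by the hydroperoxide, so that little 4 forms. The fallback uses known chemistry and brings sulfur in by ionic steps; it sets out from 1. Mukaiyama-type hydration by hydrogen-atom transfer (Co(acac)2, that is cobalt bis(acetylacetonate), cat., PhSiH3, air, THF/iPrOH; then PPh3) makes the same C1 radical by hydrogen delivery to the exocyclic CH2, with no thiol or thiyl radical present. This is a reaction class in which terpene vinylcyclobutanes are known to give ring-opened products, and it should give the ring-opened C1-methyl epoxy alcohol F1, which still depends on ring opening outrunning oxygen capture. Swern oxidation should give the epoxy ketone F2. Ene-type allylic chlorination of its only alkene (Ca(OCl)2, solid CO2, CH2Cl2/H2O, 0 °C) moves the double bond to the exocyclic position and should give the C2 allylic chloride F3. Sodium thiophenolate made from 2 (NaH, DMF, 0 °C) then displaces chloride with allylic transposition at the unhindered CH2 terminus, and the fallback comes back to the route at 5.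

Step 4. The catalyst may discriminate poorly between the quaternary C4 flank and the C6 methylene of the flexible eleven-membered ketone, giving low enantiomeric purity, or an alkene may be hydroborated. The fallback replaces asymmetric reduction by resolution and sets out from 6. NaBH4 in MeOH should give the racemic alcohol F4. (1S)-(−)-Camphanic chloride with DMAP in pyridine should give two diastereomeric esters, to be separated by chromatography or crystallisation into the (5R)-camphanate F5 and the (5S)-camphanate F6. Saponification of F5 (KOH, MeOH/H2O, 60 °C, acidic work-up) comes back to the route at 7.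

Step 3. The sulfide may inhibit the rhenium catalyst, or the Lewis-acidic metal may open the epoxide instead of abstracting its oxygen. The fallback replaces direct oxygen abstraction by double inversion through the episulfide and sets out from 5. Thiourea (MeOH, 50 °C) should convert the epoxide into the (8S,9S)-thiirane F7 with inversion at both carbons, so that the trans relationship is kept. PPh3 (toluene, 80 °C) then removes sulfur stereospecifically, and the fallback comes back to the route at 6.

Further compounds
F1 | step 1 | (8R,9R)-8,9-epoxy-1,4,4,8-tetramethylcycloundec-1-en-5-ol, C5 epimers | C[C@@]12CCC(O)C(C)(C)C/C=C(\C)CC[C@H]1O2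
F2 | step 1 | (8R,9R)-8,9-epoxy-1,4,4,8-tetramethylcycloundec-1-en-5-one | C[C@@]12CCC(=O)C(C)(C)C/C=C(\C)CC[C@H]1O2
F3 | step 1 | (8R,9R)-2-chloro-8,9-epoxy-4,4,8-trimethyl-1-methylidenecycloundecan-5-one, C2 epimers | C[C@@]12CCC(=O)C(C)(C)CC(Cl)C(=C)CC[C@H]1O2
F4 | step 4 | racemic (8E)-4,4,8-trimethyl-1-(phenylthiomethyl)cycloundeca-1,8-dien-5-ol | OC1CC/C(C)=C/CC/C(CSc2ccccc2)=C/CC1(C)C
F5 | step 4 | (1S)-camphanate of the (5R)-alcohol | CC1(C)[C@@]2(C)CC[C@@]1(OC2=O)C(=O)O[C@@H]3CC/C(C)=C/CC/C(CSc4ccccc4)=C/CC3(C)C
F6 | step 4 | (1S)-camphanate of the (5S)-alcohol | CC1(C)[C@@]2(C)CC[C@@]1(OC2=O)C(=O)O[C@H]3CC/C(C)=C/CC/C(CSc4ccccc4)=C/CC3(C)C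
F7 | step 3 | (8S,9S)-8,9-epithio-4,4,8-trimethyl-1-(phenylthiomethyl)cycloundec-1-en-5-one | C[C@]12CCC(=O)C(C)(C)C/C=C(\CSc3ccccc3)CC[C@@H]1S2
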